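## Retrosynthetic overview
1. The tertiary C–Br bond comes last. It is made from the trans-diaxial ring chlorohydrin (C4–OH, C3–Cl) by a neutral, chlorine-assisted substitution with retention.
2. The oxane is the only ring that has to be built, and it is formed second to last. A 6-endo bromoetherification joins the C7 tertiary alcohol to the C10=C11 prenyl alkene.
3. The C9–C10 bond comes from a copper-catalysed coupling of isobutenylmagnesium bromide with a C9 tosylate.
4. The key bond is C7–C8. It is made by intermolecular aldol addition of the magnesium enolate of (R)-tert-butyl p-tolylsulfinylacetate to a cyclohexyl methyl ketone, and the sulfoxide sets C7.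
5. The ketone and the intact carbocycle come from (S)-limonene: bromohydrin, trans-epoxide, chloride opening (sets C4–O and C3–Cl), silylation, ozonolysis.

**Reading of the target (assumption):** (3R,6S)-3-bromo-6-[(1S,3R,4R)-4-bromo-3-chloro-4-methylcyclohexyl]-2,2,6-trimethyloxane. With the oxanyl group equatorial, ring Br and Cl are trans-diaxial. The oxane Br is equatorial and trans to the cyclohexyl group.

**Labels:** C7 is the carbinol carbon (later oxane C6). C8 to C11 are counted along the chain away from it.

## Route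

Step 1
Reactants: 1 (S)-(−)-limonene
Product: 2 (1R,2R,4S)-2-bromo-1-methyl-4-(prop-1-en-2-yl)cyclohexan-1-ol
Conditions: NBS (1.05 equiv), acetone/H2O 4:1, 0 °C
Reagents that add atoms: N-bromosuccinimide O=C1CCC(=O)N1Br; water O
Why: Bromohydrin formation: the trisubstituted ring alkene is the more nucleophilic one, bromonium formation is reversible, and only the bromonium ion on the face opposite the isopropenyl group can be opened by water at the tertiary carbon in a way that is both Markovnikov and trans-diaxial (Fürst–Plattner rule), which sets C1 with its OH axial and cis to the side chain.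

Step 2
Reactants: 2 bromohydrin
Product: 3 (1R,2S,4S)-1,2-epoxy-p-menth-8-ene (trans-limonene oxide of the S series)
Conditions: aq NaOH (2 M), THF, 0 °C to rt
Reagents that add atoms: none
Why: Intramolecular Williamson reaction (SN2): the axial alkoxide is antiperiplanar to the axial C–Br bond and displaces bromide with inversion at C2, so the oxirane oxygen ends up cis to the isopropenyl group while C1 is untouched.

Step 3
Reactants: 3 trans-epoxide
Product: 4 (1R,2R,4S)-2-chloro-1-methyl-4-(prop-1-en-2-yl)cyclohexan-1-ol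
Conditions: LiCl (3 equiv), AcOH (2 equiv), THF, rt to 40 °C
Reagents that add atoms: lithium chloride [Li+].[Cl-]
Why: Nucleophilic epoxide opening under Fürst–Plattner control: for this epoxide the trans-diaxial path and the less hindered carbon coincide, so chloride attacks C2 with inversion and sets the axial C–Cl bond trans to the axial tertiary OH, while any cis-epoxide carried along opens at C1 to a secondary alcohol that is removed by chromatography.

Step 4
Reactants: 4 chlorohydrin
Product: 5 {[(1R,2R,4S)-2-chloro-1-methyl-4-(prop-1-en-2-yl)cyclohexyl]oxy}triethylsilane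
Conditions: TESOTf, 2,6-lutidine, CH2Cl2, −78 to 0 °C
Reagents that add atoms: triethylsilyl trifluoromethanesulfonate CC[Si](CC)(CC)OS(=O)(=O)C(F)(F)F
Why: Silyl triflate silylation of a hindered tertiary alcohol blocks alkoxide formation, and thus re-closure of the chlorohydrin to the epoxide, in the basic steps that follow, and touches no stereocentre.

Step 5
Reactants: 5 TES ether
Product: 7 1-[(1S,3R,4R)-3-chloro-4-methyl-4-(triethylsilyloxy)cyclohexyl]ethan-1-one, via secondary ozonide 6 (not isolated)
Conditions: O3, CH2Cl2, −78 °C; then Me2S, −78 °C to rt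
Reagents that add atoms: ozone [O-][O+]=O
Why: Ozonolysis (Criegee mechanism) with reductive work-up cleaves the only remaining alkene to the methyl ketone under neutral conditions, so the ring stereocentre alpha to the new carbonyl is not epimerised.

Step 6
Reactants: 8 tert-butyl acetate; 9 (1R,2S,5R)-menthyl (S)-4-methylbenzenesulfinate
Product: 11 tert-butyl 2-[(R)-(4-methylphenyl)sulfinyl]acetate, via lithium enolate of tert-butyl acetate 10 (not isolated)
Conditions: 8 (2.2 equiv), LiN(iPr)2 (2.2 equiv), THF, −78 °C; then 9, −78 to 0 °C; aq work-up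
Reagents that add atoms: none
Why: Andersen-type substitution at sulfinyl sulfur: the ester enolate displaces mentholate with clean inversion, so the (S)-sulfinate gives the (R)-sulfoxide, and the second equivalent of enolate stores the acidic product as its enolate.

Step 7 (key step)
Reactants: 11 (R)-sulfinylacetate; 7 methyl ketone
Product: 13 tert-butyl (3R)-3-[(1S,3R,4R)-3-chloro-4-methyl-4-(triethylsilyloxy)cyclohexyl]-3-hydroxy-2-[(R)-(4-methylphenyl)sulfinyl]butanoate (C2 epimers), via chloromagnesium enolate 12 (not isolated)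
Conditions: 11 (1.6 equiv), t-BuMgCl (1.5 equiv), THF, −78 °C, 30 min; then 7, −78 °C, 6–12 h; aq work-up at low temperature
Reagents that add atoms: none
Why: Intermolecular aldol addition of a chiral α-sulfinyl ester enolate (Solladié–Mioskowski reaction): magnesium chelated by enolate O and sulfinyl O fixes the enolate, the ketone is attacked from the enolate face not shielded by p-tolyl with its cyclohexyl group in the place an aldehyde R group takes and methyl in the place of H, so the (R)-sulfoxide sets the C7 configuration of the target (cyclohexyl methyl ketone, the parent of 7, is among the best ketone substrates at about 95% ee), the weakly basic enolate does not epimerise 7, and the minor C7 epimer is removed by chromatography here or at 15.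

Step 8
Reactants: 13 aldol adduct
Product: 14 tert-butyl (3S)-3-[(1S,3R,4R)-3-chloro-4-methyl-4-(triethylsilyloxy)cyclohexyl]-3-hydroxybutanoate
Conditions: aluminium amalgam (Al foil, 2% aq HgCl2), THF/H2O 9:1, 0 °C to rt
Reagents that add atoms: none
Why: Reductive desulfinylation by electron transfer cleaves only the C–S bond activated by the ester, which removes the auxiliary and the stereorandom C2 centre and leaves C–Cl, silyl ether and the C7 carbinol untouched (the C7 descriptor changes from R to S only because sulfur is gone).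

Step 9
Reactants: 14 β-hydroxy ester
Product: 15 (3S)-3-[(1S,3R,4R)-3-chloro-4-methyl-4-(triethylsilyloxy)cyclohexyl]butane-1,3-diol
Conditions: LiAlH4, Et2O, 0 °C
Reagents that add atoms: none
Why: Hydride reduction of the ester is fast at 0 °C, where the hindered secondary chloride and the silyl ether are inert and the aluminium alkoxide of the carbinol does not undergo retro-aldol cleavage.

Step 10
Reactants: 15 diol
Product: 16 (3S)-3-[(1S,3R,4R)-3-chloro-4-methyl-4-(triethylsilyloxy)cyclohexyl]-3-hydroxybutyl 4-methylbenzenesulfonate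
Conditions: TsCl (1.1 equiv), Et3N, DMAP (cat.), CH2Cl2, 0 °C
Reagents that add atoms: 4-toluenesulfonyl chloride Cc1ccc(cc1)S(=O)(=O)Cl
Why: Sulfonylation is fully selective for the primary over the tertiary hydroxyl on steric grounds.

Step 11
Reactants: 16 hydroxy tosylate
Product: 17 (3S)-3-[(1S,3R,4R)-3-chloro-4-methyl-4-(triethylsilyloxy)cyclohexyl]-3-(triethylsilyloxy)butyl 4-methylbenzenesulfonate
Conditions: TESOTf, 2,6-lutidine, CH2Cl2, −40 to 0 °C
Reagents that add atoms: triethylsilyl trifluoroacetate-free reagent triethylsilyl trifluoromethanesulfonate CC[Si](CC)(CC)OS(=O)(=O)C(F)(F)F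
Why: Silylation of the C7 tertiary alcohol rules out a γ-alkoxide in the next step, which would close to an oxetane and consume Grignard reagent.

Step 12
Reactants: 17 bis-silyl tosylate; 18 2-methylprop-1-en-1-ylmagnesium bromide
Product: 19 triethyl{[(2S)-2-[(1S,3R,4R)-3-chloro-4-methyl-4-(triethylsilyloxy)cyclohexyl]-6-methylhept-5-en-2-yl]oxy}silane
Conditions: 18 (3 equiv, 0.5 M in THF), Li2CuCl4 (5 mol%), THF, −30 to 0 °C
Reagents that add atoms: 2-methylprop-1-en-1-ylmagnesium bromide (18) CC(C)=C[Mg]Br
Why: Kochi-type copper-catalysed cross-coupling of an alkenyl Grignard reagent with an unhindered primary tosylate installs the C10=C11 prenyl terminus, and the secondary ring chloride does not couple under these conditions.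

Step 13
Reactants: 19 bis-silyl ether
Product: 20 (1R,2R,4S)-2-chloro-4-[(2S)-2-hydroxy-6-methylhept-5-en-2-yl]-1-methylcyclohexan-1-ol
Conditions: HF·pyridine, pyridine, THF, 0 °C to rt
Reagents that add atoms: none
Why: Fluoride-driven desilylation in a buffered, weakly acidic medium frees both tertiary alcohols without ever forming an alkoxide (no epoxide re-closure) and is too mild to protonate the prenyl alkene.

Step 14
Reactants: 20 chloro diol
Product: 21 (3R,6S)-3-bromo-6-[(1S,3R,4R)-3-chloro-4-hydroxy-4-methylcyclohexyl]-2,2,6-trimethyloxane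
Conditions: 2,4,4,6-tetrabromocyclohexa-2,5-dien-1-one (TBCO, 1.1 equiv), MeNO2, 0 °C to rt, dark; chromatography
Reagents that add atoms: TBCO O=C1C(Br)=CC(Br)(Br)C=C1Br
Why: Bromoetherification: the C7 hydroxyl opens the bromonium ion at the tertiary carbon C11 (Markovnikov, 6-endo) through a chair-like transition state with Br and the bulky cyclohexyl group equatorial and the C7 methyl axial, which sets C10 trans to the cyclohexyl group, while the ring OH cannot reach the alkene and the oxolane (5-exo) isomer and the C10 epimer are separated off.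

Step 15
Reactants: 22 1-chloro-N,N,2-trimethylprop-1-en-1-amine
Product: 23 1-bromo-N,N,2-trimethylprop-1-en-1-amine
Conditions: CH2Br2 (excess, neat), reflux; distillation under N2
Reagents that add atoms: dibromomethane BrCBr
Why: Halogen exchange through the keteniminium chloride: chloride is consumed by SN2 attack on CH2Br2 and the bromide set free recombines to the α-bromoenamine, driven by the excess of CH2Br2.

Step 16
Reactants: 21 tertiary alcohol; 23 α-bromoenamine
Product: 25 (3R,6S)-3-bromo-6-[(1S,3R,4R)-4-bromo-3-chloro-4-methylcyclohexyl]-2,2,6-trimethyloxane, via alkoxyiminium bromide 24 (not isolated)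
Conditions: 23 (1.5 equiv), CH2Cl2, 0 °C to rt
Reagents that add atoms: 1-bromo-N,N,2-trimethylprop-1-en-1-amine (23) CC(C)=C(Br)N(C)C
Why: Neutral deoxybromination with a Ghosez-type α-haloenamine: the alcohol adds to the keteniminium form to give 24, whose axial C–O bond is antiperiplanar to the axial C–Cl bond, so ionisation is assisted by chlorine and bromide enters the tertiary centre axially and anti to Cl (the Markovnikov and trans-diaxial mode), which means net retention at C4, and no HBr is set free so the di-tertiary oxane ether survives.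

## Compound list
1 | (S)-(−)-limonene | CC(=C)[C@H]1CCC(C)=CC1 | starting material
2 | (1R,2R,4S)-2-bromo-1-methyl-4-(prop-1-en-2-yl)cyclohexan-1-ol | CC(=C)[C@H]1CC[C@@](C)(O)[C@H](Br)C1 | intermediate
3 | (1R,2S,4S)-1,2-epoxy-p-menth-8-ene, oxirane O cis to isopropenyl | CC(=C)[C@H]1CC[C@@]2(C)O[C@H]2C1 | intermediate
4 | (1R,2R,4S)-2-chloro-1-methyl-4-(prop-1-en-2-yl)cyclohexan-1-ol | CC(=C)[C@H]1CC[C@@](C)(O)[C@H](Cl)C1 | intermediate
5 | TES ether of 4 | CC(=C)[C@H]1CC[C@@](C)(O[Si](CC)(CC)CC)[C@H](Cl)C1 | intermediate
6 | secondary ozonide of 5 (1,2,4-trioxolane, ozonide carbon unassigned) | CC1(OCOO1)[C@H]2CC[C@@](C)(O[Si](CC)(CC)CC)[C@H](Cl)C2 | intermediate (not isolated)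
7 | 1-[(1S,3R,4R)-3-chloro-4-methyl-4-(triethylsilyloxy)cyclohexyl]ethan-1-one | CC(=O)[C@H]1CC[C@@](C)(O[Si](CC)(CC)CC)[C@H](Cl)C1 | intermediate
8 | tert-butyl acetate | CC(=O)OC(C)(C)C | starting material
9 | (1R,2S,5R)-menthyl (S)-4-methylbenzenesulfinate | CC(C)[C@@H]1CC[C@@H](C)C[C@H]1O[S@](=O)c1ccc(C)cc1 | starting material
10 | lithium enolate of tert-butyl acetate | [Li]OC(=C)OC(C)(C)C | intermediate (not isolated)
11 | tert-butyl 2-[(R)-(4-methylphenyl)sulfinyl]acetate | CC(C)(C)OC(=O)C[S@@](=O)c1ccc(C)cc1 | intermediate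
12 | chloromagnesium enolate of 11 | CC(C)(C)OC(O[Mg]Cl)=C[S@@](=O)c1ccc(C)cc1 | intermediate (not isolated)
13 | aldol adduct, C2 epimers, C7 arranged in space as in 14 | CC(C)(C)OC(=O)C([S@@](=O)c1ccc(C)cc1)[C@](C)(O)[C@H]2CC[C@@](C)(O[Si](CC)(CC)CC)[C@H](Cl)C2 | intermediate
14 | tert-butyl (3S)-3-[(1S,3R,4R)-3-chloro-4-methyl-4-(triethylsilyloxy)cyclohexyl]-3-hydroxybutanoate | CC(C)(C)OC(=O)C[C@](C)(O)[C@H]1CC[C@@](C)(O[Si](CC)(CC)CC)[C@H](Cl)C1 | intermediate
15 | (3S)-3-[(1S,3R,4R)-3-chloro-4-methyl-4-(triethylsilyloxy)cyclohexyl]butane-1,3-diol | OCC[C@](C)(O)[C@H]1CC[C@@](C)(O[Si](CC)(CC)CC)[C@H](Cl)C1 | intermediate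
16 | primary tosylate of 15 | Cc1ccc(cc1)S(=O)(=O)OCC[C@](C)(O)[C@H]2CC[C@@](C)(O[Si](CC)(CC)CC)[C@H](Cl)C2 | intermediate
17 | C7 TES ether of 16 | Cc1ccc(cc1)S(=O)(=O)OCC[C@](C)(O[Si](CC)(CC)CC)[C@H]2CC[C@@](C)(O[Si](CC)(CC)CC)[C@H](Cl)C2 | intermediate
18 | 2-methylprop-1-en-1-ylmagnesium bromide | CC(C)=C[Mg]Br | starting material
19 | bis-TES ether of 20 | CC(C)=CCC[C@](C)(O[Si](CC)(CC)CC)[C@H]1CC[C@@](C)(O[Si](CC)(CC)CC)[C@H](Cl)C1 | intermediate
20 | (1R,2R,4S)-2-chloro-4-[(2S)-2-hydroxy-6-methylhept-5-en-2-yl]-1-methylcyclohexan-1-ol | CC(C)=CCC[C@](C)(O)[C@H]1CC[C@@](C)(O)[C@H](Cl)C1 | intermediate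
21 | (3R,6S)-3-bromo-6-[(1S,3R,4R)-3-chloro-4-hydroxy-4-methylcyclohexyl]-2,2,6-trimethyloxane | CC1(C)O[C@](C)([C@H]2CC[C@@](C)(O)[C@H](Cl)C2)CC[C@H]1Br | intermediate
22 | 1-chloro-N,N,2-trimethylprop-1-en-1-amine | CC(C)=C(Cl)N(C)C | starting material
23 | 1-bromo-N,N,2-trimethylprop-1-en-1-amine | CC(C)=C(Br)N(C)C | intermediate
24 | alkoxyiminium bromide from 21 and 23 | CC1(C)O[C@](C)([C@H]2CC[C@@](C)(OC(C(C)C)=[N+](C)C)[C@H](Cl)C2)CC[C@H]1Br.[Br-] | intermediate (not isolated)
25 | (3R,6S)-3-bromo-6-[(1S,3R,4R)-4-bromo-3-chloro-4-methylcyclohexyl]-2,2,6-trimethyloxane | CC1(C)O[C@](C)([C@H]2CC[C@@](C)(Br)[C@H](Cl)C2)CC[C@H]1Br | target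

## Step count
- Total steps: 16.
- Longest linear sequence: 14 (steps 1–5, 7–14, 16).
- Steps 6 and 15 are side branches.

## The three steps most likely to fail

**Step 16.** The carbinol is deactivated by the neighbouring chlorine. Loss of a proton from the cation to give alkenes, or incomplete retention, can compete with bromide capture.

The fallback replaces substitution by elimination followed by addition. It sets out from 21. SOCl2 and pyridine in CH2Cl2 at 0 °C remove the axial OH by anti elimination. This gives (3R,6S)-3-bromo-6-[(1S,5R)-5-chloro-4-methylcyclohex-3-en-1-yl]-2,2,6-trimethyloxane F5, together with some (3R,6S)-3-bromo-6-[(1S,3R)-3-chloro-4-methylidenecyclohexyl]-2,2,6-trimethyloxane F6. The equatorial H on the chlorine-bearing carbon cannot take part, so no vinyl chloride forms.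

The alkene mixture is treated with dry HBr (1.1 equiv) in CH2Cl2 at −78 to −40 °C. Both alkenes are protonated to the same tertiary cation, and bromide adds axially and anti to C–Cl. This Markovnikov hydrobromination comes back to the route at 25.

**Step 14.** The 5-exo oxolane isomer and the C10 epimer compete, so the isolated yield may be only 30–45%.

The fallback separates ring closure from bromination. It sets out from 20. Hg(OCOCF3)2 in MeNO2 at 0 °C effects a reversible, strongly Markovnikov oxymercuration. The product is the thermodynamic all-equatorial [(3R,6S)-6-[(1S,3R,4R)-3-chloro-4-hydroxy-4-methylcyclohexyl]-2,2,6-trimethyloxan-3-yl]mercury trifluoroacetate F3.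

Aqueous KBr converts F3 into the corresponding organomercury bromide F4. Br2 and LiBr in pyridine under O2 in the dark then cleave the C–Hg bond by the polar pathway with retention. This gives the equatorial bromide and comes back at 21.

**Step 7.** The level of induction on this particular ketone, slow addition and retro-aldol loss on work-up are the uncertainties.

The fallback builds the same C7–C8 bond by catalytic asymmetric carbonyl allylation. It sets out from 7. The reagents are Sn(CH2CH=CH2)4, Ti(OiPr)4 and BINOL (20–30 mol%, antipode picked in a test run) with iPrOH in CH2Cl2 at rt. They give (2S)-2-[(1S,3R,4R)-3-chloro-4-methyl-4-(triethylsilyloxy)cyclohexyl]pent-4-en-2-ol F1.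

Ozonolysis of F1 in CH2Cl2/MeOH at −78 °C gives (3S)-3-[(1S,3R,4R)-3-chloro-4-methyl-4-(triethylsilyloxy)cyclohexyl]-3-hydroxybutanal F2. NaBH4 reduces F2 in the same flask, and the sequence comes back at 15.

## Further compounds
F1 | step 7 | (2S)-2-[(1S,3R,4R)-3-chloro-4-methyl-4-(triethylsilyloxy)cyclohexyl]pent-4-en-2-ol | C=CC[C@](C)(O)[C@H]1CC[C@@](C)(O[Si](CC)(CC)CC)[C@H](Cl)C1
F2 | step 7 | (3S)-3-[(1S,3R,4R)-3-chloro-4-methyl-4-(triethylsilyloxy)cyclohexyl]-3-hydroxybutanal | O=CC[C@](C)(O)[C@H]1CC[C@@](C)(O[Si](CC)(CC)CC)[C@H](Cl)C1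
F3 | step 14 | [(3R,6S)-6-[(1S,3R,4R)-3-chloro-4-hydroxy-4-methylcyclohexyl]-2,2,6-trimethyloxan-3-yl]mercury trifluoroacetate | CC1(C)O[C@](C)([C@H]2CC[C@@](C)(O)[C@H](Cl)C2)CC[C@H]1[Hg]OC(=O)C(F)(F)F
F4 | step 14 | [(3R,6S)-6-[(1S,3R,4R)-3-chloro-4-hydroxy-4-methylcyclohexyl]-2,2,6-trimethyloxan-3-yl]mercury bromide | CC1(C)O[C@](C)([C@H]2CC[C@@](C)(O)[C@H](Cl)C2)CC[C@H]1[Hg]Br
F5 | step 16 | (3R,6S)-3-bromo-6-[(1S,5R)-5-chloro-4-methylcyclohex-3-en-1-yl]-2,2,6-trimethyloxane | CC1(C)O[C@](C)([C@H]2CC=C(C)[C@H](Cl)C2)CC[C@H]1Br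
F6 | step 16 | (3R,6S)-3-bromo-6-[(1S,3R)-3-chloro-4-methylidenecyclohexyl]-2,2,6-trimethyloxane | CC1(C)O[C@](C)([C@H]2CCC(=C)[C@H](Cl)C2)CC[C@H]1Br
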